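Numbering used throughout: chroman-4-one numbering for the bicycle (O1, C2, C3, C4, C4a, C5 to C8, C8a); Cα is the benzylic carbon of the side chain on C8. Ring A is the benzene ring, ring B the dihydropyranone ring.

## Analysis of the target

The target is a chroman-4-one. Ring A (C4a, C5, C6, C7, C8, C8a) is a benzene ring in which every carbon is substituted, and ring B (O1, C2, C3, C4, C4a, C8a) is a dihydropyranone. Ring A carries a hydroxyl at C5 hydrogen-bonded to the C4 carbonyl, a prenyl group at C6, a methoxy group at C7 and, at C8, the branch CH(Ph)CH2CO2H. There are three stereocentres: C2 (S) and C3 (R) carry cis methyl groups, and Cα (R) is a diarylmethine lodged between the ortho oxygens O1 and O7. Cα and the C2/C3 pair are too far apart to influence each other, so each has to be set independently. C3 is α to the ketone and can epimerise to the trans isomer, the β-aryloxy ketone can open by retro-oxa-Michael reaction under base, the prenyl alkene cyclises onto neighbouring oxygens in strong acid, and the free acid forbids a late saponification next to these groups. The main difficulty is the hexasubstituted ring A, with three differentiated oxygens and two different carbon substituents at C6 and C8, plus a stereocentre on its most crowded carbon. The strategy rests on two features. O5 and O7 stand 1,3 to each other with O5 peri to C4=O, which is the pattern a 1,3-dimethoxy-1-silyloxy diene leaves after cycloaddition and aromatisation. The C4a–C8a bond is the enone double bond of a 2,3-dihydro-4H-pyran-4-one, so ring B, with C2 and C3 already in place, can be the two-carbon partner.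

## Retrosynthetic reasoning

**24 from 23.** Only two Si–O bonds are cut: the silyl ester and the O5 silyl ether of 23. This keeps the last step to a mild acidic methanolysis that cannot touch C3, the prenyl group or Cα.

**23 from 10 and 20.** The bonds C8–C8a and C5–C4a are cut. These two bonds separate the four contiguous functionalised carbons of ring A (C5 to C8, with O5, prenyl, O7 and the Cα branch) from the two carbons it shares with ring B. Ring B stays whole with both stereocentres, and Cα ends up on an open chain where it can come from a symmetrical precursor. Forward, diene 10 must add to the enone C5=C6 of 20 with its CH terminus on the oxygen-bearing carbon, and the adduct must lose two small molecules to aromatise. A halogen at C5 of the dienophile could also leave as HX, but it lowers the LUMO of a vinylogous ester too little for a hindered diene. The sulfinyl group of 20 activates more strongly, polarises the alkene in the same sense as the ketone, and leaves by thermal syn elimination without base. Methanol from the ketal carbon completes the aromatisation and leaves O5 silylated and O7 methylated.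

**20 from 18.** The O1–C6 bond and the C5=C6 double bond of the pyranone are cut, with C6 as a one-carbon unit at the formate oxidation level. Forward, a formamide acetal condenses with the active methylene of β-keto sulfoxide 18 and the secondary hydroxyl closes the ring. No bond to C2 or C3 is made or broken.

**18 from 15 and 16; 15 from 14; 14 from 11 and 12.** The C–C bond between the ketone carbon and the sulfinyl-bearing methylene is cut, giving Weinreb amide 15 and sulfoxide 16. Amide 15 comes from imide 14, and 14 from a syn aldol between propionyl imide 11 and acetaldehyde 12. That aldol sets the future C2 and C3 with the cis relationship in one step.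

**10 from 8.** The two O–Si bonds are cut. Forward, acid 8 is doubly deprotonated (carboxylate, then the γ-position of the β-methoxy enoate) and silylated on both oxygens. The carboxylate shields its own α-methylene from the base, which is why the acid is freed before this step.

**8 from 7; 7 from 6; 6 from 4 and 5; 4 from 2; 2 from 1.** In turn: removal of an allyl ester (8 from 7), the O–CH3 bond of the enol ether (7 from 6), the C6–prenyl bond (6 from β-keto ester 4 and prenyl bromide 5), and the C5–C6 bond of 4 by two-carbon homologation of hemiester 2. Hemiester 2 comes from anhydride 1 by desymmetrising alcoholysis, which creates Cα as the only stereocentre of this branch.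

## Alternatives that were turned down

**Alternative 1:** Disconnection of O1–C8a. Forward, a monovalent-copper-catalysed intramolecular etherification joins the C2 hydroxyl of an aldol-derived diol to an aryl bromide at C8a. C4 is kept as a carbinol so that no base-sensitive β-aryloxy ketone is present, and the product is the chromanol A1.
- For: both ring-B centres come from a reliable aldol, the C–O coupling does not break the carbinol C–O bond and so retains configuration, and the reaction type is well established. On precedent for its key step it is stronger than the chosen route.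
- Against: A1 is only the bicyclic core. C6 and C8 are still C–H, both flanked by two oxygens and hard to tell apart. The prenyl group, the whole Cα branch (a late enantioselective diarylmethine on a di-ortho-substituted arene) and the C4 oxidation are still to come, on a long linear sequence.
- Comparison: the chosen route accepts a riskier key step but places all six ring-A substituents by construction and carries Cα from a symmetrical precursor.

**Alternative 2:** Danheiser benzannulation. A 4-substituted cyclobutenone carrying the Cα chain, the methoxy and the prenyl group opens to a vinylketene, which combines with an alkoxyalkyne to form C8a–C4a and C5–C6 and give the phenol A2.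
- For: the regiochemistry is fixed by the mechanism, Cα can come from the same glutarate source, and the reaction class is known. For ring A alone it is at least as safe as the chosen cycloaddition.
- Against: in A2, C4a is C–H and O5 is an ethyl ether. Ring B must then be appended by acylation and O-closure, where the usual thermodynamic closures favour the trans-2,3 isomer and an aldol/inversion sequence would be needed for cis. The ethyl ether must be cleaved beside a methyl ether, and the trisubstituted cyclobutenone itself takes several steps.
- Comparison: the chosen route brings ring B in with C2 and C3 already fixed, so no stereocentre is created after the arene exists.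

**Alternative 3:** Disconnection of C3–C4. A chiral triazolium-derived carbene converts a C4a aldehyde into a Breslow intermediate that adds across the alkene of an O8a but-3-en-2-yl ether, making C3–C4 and the C3 methyl and closing ring B to give A3.
- For: it is the last C–C bond on a complete arene, C2 comes from a simple chiral allylic alcohol, and the hydroacylation is known on simple salicylaldehyde ethers, which the chosen key step cannot claim.
- Against: the aldehyde sits between two ortho substituents on a hexasubstituted ring, which hinders Breslow-intermediate formation. The new C3 centre is tertiary and α to the new ketone under basic carbene conditions, so the cis isomer is at risk. The hexasubstituted arene with Cα is needed before the key step and is not helped by it.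
- Comparison: the chosen route is stronger on C3 (set by aldol, never exposed to base afterwards) and on convergence; it is weaker on precedent for the key step.

Key step: step 11

Assumption: the sense of induction in step 1 is assigned by analogy with related anhydride alcoholyses; should the quinine-derived catalyst deliver the S hemiester, its quinidine-derived pseudoenantiomer is used instead.
Remark: sulfoxide 16 is used as the racemate, so 18 to 21 are mixtures of sulfur epimers; this has no consequence because sulfur is lost in step 11.

## Route

Step 1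
Reactants: 1 3-phenylglutaric anhydride
Product: 2 (R)-5-(allyloxy)-5-oxo-3-phenylpentanoic acid
Conditions: allyl alcohol (3 equiv), 9-amino-9-deoxy-epi-quinine 3,5-bis(trifluoromethyl)phenyl thiourea (10 mol%), MTBE, −20 °C; crystallisation of an amine salt if needed
Reagents that add atoms: allyl alcohol, C=CCO
Why: Organocatalytic desymmetrising alcoholysis of a prochiral 3-substituted glutaric anhydride; the bifunctional cinchona catalyst activates one enantiotopic carbonyl by hydrogen bonding while its quinuclidine delivers the alcohol, which sets Cα.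

Step 2
Reactants: 2 (R)-5-(allyloxy)-5-oxo-3-phenylpentanoic acid
Product: 4 1-allyl 7-methyl (3R)-5-oxo-3-phenylheptanedioate, via acyl imidazolide 3 (not isolated)
Conditions: 1,1'-carbonyldiimidazole (CDI), THF, rt; then Mg(O2CCH2CO2Me)2, THF, rt → 40 °C; aq. HCl
Reagents that add atoms: magnesium bis(methyl malonate), COC(=O)CC(=O)[O-].COC(=O)CC(=O)[O-].[Mg+2]
Why: Masamune–Brooks homologation; the acyl imidazolide C-acylates the magnesium malonate half-ester and decarboxylation gives the β-keto ester under near-neutral conditions that leave the allyl ester and Cα untouched.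

Step 3
Reactants: 4 1-allyl 7-methyl (3R)-5-oxo-3-phenylheptanedioate; 5 prenyl bromide
Product: 6 1-allyl 7-methyl (3R)-6-(3-methylbut-2-en-1-yl)-5-oxo-3-phenylheptanedioate (C6 epimers)
Conditions: K2CO3, acetone, 50 °C
Reagents that add atoms: none
Why: C-alkylation of a β-keto ester enolate with a soft allylic bromide; only the methylene between the two carbonyls is acidic enough for K2CO3, so the distal ester and Cα are unaffected, and the C6 epimers converge in step 4.

Step 4
Reactants: 6 1-allyl 7-methyl (3R)-6-(3-methylbut-2-en-1-yl)-5-oxo-3-phenylheptanedioate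
Product: 7 1-allyl 7-methyl (3R)-5-methoxy-6-(3-methylbut-2-en-1-yl)-3-phenylhept-5-enedioate (E/Z mixture)
Conditions: Cs2CO3, Me2SO4, DMF, 0 °C → rt
Reagents that add atoms: dimethyl sulfate, COS(=O)(=O)OC
Why: O-alkylation of a β-keto ester enolate; the weakly ion-paired caesium enolate in DMF meets the hard electrophile at oxygen, and C-methylation is further disfavoured because it would build a quaternary carbon beside the prenyl group; both enol ether geometries are usable in step 6.

Step 5
Reactants: 7 1-allyl 7-methyl (3R)-5-methoxy-6-(3-methylbut-2-en-1-yl)-3-phenylhept-5-enedioate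
Product: 8 (3R)-5,7-dimethoxy-6-(3-methylbut-2-en-1-yl)-7-oxo-3-phenylhept-5-enoic acid
Conditions: Pd(PPh3)4 (5 mol%), morpholine, THF, rt; pH 4 buffer wash
Reagents that add atoms: none
Why: Tsuji–Trost deallylation with zerovalent palladium and morpholine as allyl acceptor is neutral, so the acid-labile enol ether, the methyl ester and the prenyl group (not an allylic electrophile) survive.

Step 6
Reactants: 8 (3R)-5,7-dimethoxy-6-(3-methylbut-2-en-1-yl)-7-oxo-3-phenylhept-5-enoic acid
Product: 10 trimethylsilyl (3S,4Z)-5,7-dimethoxy-6-(3-methylbut-2-en-1-yl)-3-phenyl-7-[(trimethylsilyl)oxy]hepta-4,6-dienoate, via dilithium dienolate carboxylate 9 (not isolated)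
Conditions: LiN(iPr)2 (2.3 equiv), THF, −78 °C; Me3SiCl (2.5 equiv), −78 °C → rt; filtration under Ar, used crude
Reagents that add atoms: chlorotrimethylsilane, C[Si](C)(C)Cl
Why: γ-Deprotonation of a β-methoxy enoate and O-silylation of the dienolate, the standard entry to 1,3-dialkoxy-1-silyloxy dienes; the first equivalent of base forms the carboxylate, which protects its own α-methylene, and allylic strain against the substituted C6 should place C3 trans to C6 on the new C4=C5 bond (the Z descriptor arises only because OMe outranks C6). Cα–H is not acidic; its descriptor changes to S by priority only.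

Step 7
Reactants: 11 (R)-4-benzyl-3-propionyloxazolidin-2-one; 12 acetaldehyde
Product: 14 (R)-4-benzyl-3-[(2R,3S)-3-hydroxy-2-methylbutanoyl]oxazolidin-2-one, via dibutylboron Z-enolate 13 (not isolated)
Conditions: Bu2BOTf, iPr2NEt, CH2Cl2, 0 °C; 12, −78 → 0 °C; H2O2, MeOH, pH 7 buffer
Reagents that add atoms: none
Why: Evans syn aldol; the Z boron enolate reacts through a chair transition state on the face away from the benzyl group of the R auxiliary, setting the α-methyl centre (future C3) and the carbinol (future C2) as 2R,3S, which is the syn arrangement that becomes cis-2,3 in ring B.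

Step 8
Reactants: 14 (R)-4-benzyl-3-[(2R,3S)-3-hydroxy-2-methylbutanoyl]oxazolidin-2-one
Product: 15 (2R,3S)-3-hydroxy-N-methoxy-N,2-dimethylbutanamide
Conditions: MeNHOMe·HCl, AlMe3, CH2Cl2, −20 °C → rt; aq. HCl
Reagents that add atoms: N,O-dimethylhydroxylamine hydrochloride, CNOC.Cl
Why: Aluminium-amide transamination of the imide to the Weinreb amide, assisted by the free β-hydroxyl; the α-centre is not epimerised and the auxiliary is recovered.

Step 9
Reactants: 15 (2R,3S)-3-hydroxy-N-methoxy-N,2-dimethylbutanamide; 16 methyl phenyl sulfoxide
Product: 18 (3R,4S)-4-hydroxy-3-methyl-1-(phenylsulfinyl)pentan-2-one (sulfur epimers), via lithiated sulfoxide 17 (not isolated)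
Conditions: 16 (3.3 equiv), LiN(iPr)2 (3.3 equiv), THF, −78 °C; then 15, −78 → −20 °C; aq. NH4Cl
Reagents that add atoms: none
Why: Acylation of an α-sulfinyl carbanion by a Weinreb amide; the chelated tetrahedral intermediate prevents over-addition, and the product is held as its doubly stabilised enolate, which protects the adjacent methyl-bearing centre from epimerisation and the aldol unit from retro-aldol cleavage.

Step 10
Reactants: 18 (3R,4S)-4-hydroxy-3-methyl-1-(phenylsulfinyl)pentan-2-one
Product: 20 (2S,3R)-2,3-dimethyl-5-(phenylsulfinyl)-2,3-dihydro-4H-pyran-4-one (sulfur epimers), via enaminone 19 (not isolated)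
Conditions: Me2NCH(OMe)2, THF, rt; then CF3CO2H, CH2Cl2, 0 °C → rt
Reagents that add atoms: N,N-dimethylformamide dimethyl acetal, COC(OC)N(C)C
Why: Condensation of the active methylene with the formamide acetal gives the enaminone, and acid-promoted 6-endo-trig addition–elimination by the secondary hydroxyl (loss of Me2NH) closes the dihydropyranone, as known for δ-hydroxy-β-keto esters; no bond to C2 or C3 is broken.

Step 11
Reactants: 10 trimethylsilyl (3S,4Z)-5,7-dimethoxy-6-(3-methylbut-2-en-1-yl)-3-phenyl-7-[(trimethylsilyl)oxy]hepta-4,6-dienoate; 20 (2S,3R)-2,3-dimethyl-5-(phenylsulfinyl)-2,3-dihydro-4H-pyran-4-one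
Product: 23 trimethylsilyl (3R)-3-[(2S,3R)-7-methoxy-2,3-dimethyl-6-(3-methylbut-2-en-1-yl)-4-oxo-5-[(trimethylsilyl)oxy]chroman-8-yl]-3-phenylpropanoate, via cycloadduct 21 (not isolated), via cyclohexadiene ketal 22 (not isolated)
Conditions: 10 (1.5 equiv), PhMe, rt → 70 °C, Ar; crude product taken into step 12
Reagents that add atoms: none
Why: Proposed new method: a thermal [4+2] cycloaddition of a 1,3-dialkoxy-1-silyloxy diene to a 5-sulfinyl-2,3-dihydro-4H-pyran-4-one with aromatisation in the same flask has not been shown, and the closest known reactions are the Diels–Alder/aromatisation of such dienes with halo-quinones and the cycloaddition with sulfenic acid loss of 3-sulfinylchromones. The diene HOMO is largest at its CH terminus (future C8) and the dienophile LUMO, lowered by the geminal ketone and sulfinyl group, is largest at the oxygen-bearing carbon (future C8a), so C8–C8a forms first and the oxocarbenium-like ketene acetal carbon then closes onto the sulfinyl-stabilised α-carbon to form C5–C4a, in an asynchronous or stepwise Michael-then-closure sequence that ends at the same cis-fused adduct 21. Ring A is closed as a six-membered ring by the [4+2] mode, which in the stepwise limit is a 6-(enolexo)-exo-trig closure. In 21 the sulfinyl group and H8a are cis, so a five-centre syn elimination of PhSOH gives 22, whose C5 is a doubly allylic mixed ketal; 1,4-loss of MeOH across C5 and C8 then aromatises ring A and leaves O5 as the silyl ether. No new stereocentre survives, because C4a, C5, C8 and C8a all become sp2, so endo/exo and facial selectivity do not matter; C2, C3 and Cα carry no hydrogen that is acidic under neutral thermal conditions (Cα returns to the R descriptor by priority only). The selectivity needed is regiochemical and is secured by the matched polarisation of the two partners and by C8a–H being the only hydrogen available to the sulfoxide elimination. Excess diene absorbs PhSOH and MeOH, and any loss of silyl groups is harmless because step 12 removes them.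

Step 12
Reactants: 23 trimethylsilyl (3R)-3-[(2S,3R)-7-methoxy-2,3-dimethyl-6-(3-methylbut-2-en-1-yl)-4-oxo-5-[(trimethylsilyl)oxy]chroman-8-yl]-3-phenylpropanoate
Product: 24 (3R)-3-[(2S,3R)-5-hydroxy-7-methoxy-2,3-dimethyl-6-(3-methylbut-2-en-1-yl)-4-oxochroman-8-yl]-3-phenylpropanoic acid
Conditions: citric acid, MeOH, rt
Reagents that add atoms: none
Why: Acid-catalysed methanolysis of a silyl ester and an aryl silyl ether; citric acid is too weak to cyclise or hydrate the prenyl group or to epimerise C3, and the freed 5-OH is held by hydrogen bonding to C4=O.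

## Compound list

1 | 3-phenylglutaric anhydride | O=C1CC(CC(=O)O1)c1ccccc1 | starting material
2 | (R)-5-(allyloxy)-5-oxo-3-phenylpentanoic acid | OC(=O)C[C@H](CC(=O)OCC=C)c1ccccc1 | intermediate
3 | allyl (R)-5-(1H-imidazol-1-yl)-5-oxo-3-phenylpentanoate (acyl imidazolide, not isolated) | O=C(C[C@H](CC(=O)OCC=C)c1ccccc1)n1ccnc1 | intermediate
4 | 1-allyl 7-methyl (3R)-5-oxo-3-phenylheptanedioate | COC(=O)CC(=O)C[C@H](CC(=O)OCC=C)c1ccccc1 | intermediate
5 | prenyl bromide (1-bromo-3-methylbut-2-ene) | CC(C)=CCBr | starting material
6 | 1-allyl 7-methyl (3R)-6-(3-methylbut-2-en-1-yl)-5-oxo-3-phenylheptanedioate (C6 epimers) | COC(=O)C(CC=C(C)C)C(=O)C[C@H](CC(=O)OCC=C)c1ccccc1 | intermediate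
7 | 1-allyl 7-methyl (3R)-5-methoxy-6-(3-methylbut-2-en-1-yl)-3-phenylhept-5-enedioate (E/Z mixture) | COC(=O)C(CC=C(C)C)=C(OC)C[C@H](CC(=O)OCC=C)c1ccccc1 | intermediate
8 | (3R)-5,7-dimethoxy-6-(3-methylbut-2-en-1-yl)-7-oxo-3-phenylhept-5-enoic acid | COC(=O)C(CC=C(C)C)=C(OC)C[C@H](CC(=O)O)c1ccccc1 | intermediate
9 | dilithium (3S,4Z)-5,7-dimethoxy-6-(3-methylbut-2-en-1-yl)-7-oxido-3-phenylhepta-4,6-dienoate (not isolated) | [Li+].[Li+].COC([O-])=C(CC=C(C)C)/C(OC)=C/[C@H](CC(=O)[O-])c1ccccc1 | intermediate
10 | trimethylsilyl (3S,4Z)-5,7-dimethoxy-6-(3-methylbut-2-en-1-yl)-3-phenyl-7-[(trimethylsilyl)oxy]hepta-4,6-dienoate | COC(O[Si](C)(C)C)=C(CC=C(C)C)/C(OC)=C/[C@H](CC(=O)O[Si](C)(C)C)c1ccccc1 | intermediate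
11 | (R)-4-benzyl-3-propionyloxazolidin-2-one | CCC(=O)N1[C@H](Cc2ccccc2)COC1=O | starting material
12 | acetaldehyde | CC=O | starting material
13 | (R,Z)-4-benzyl-3-{1-[(dibutylboranyl)oxy]prop-1-en-1-yl}oxazolidin-2-one (not isolated) | C/C=C(\OB(CCCC)CCCC)N1[C@H](Cc2ccccc2)COC1=O | intermediate
14 | (R)-4-benzyl-3-[(2R,3S)-3-hydroxy-2-methylbutanoyl]oxazolidin-2-one | O[C@@H](C)[C@@H](C)C(=O)N1[C@H](Cc2ccccc2)COC1=O | intermediate
15 | (2R,3S)-3-hydroxy-N-methoxy-N,2-dimethylbutanamide | O[C@@H](C)[C@@H](C)C(=O)N(C)OC | intermediate
16 | methyl phenyl sulfoxide (racemic) | CS(=O)c1ccccc1 | starting material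
17 | [(phenylsulfinyl)methyl]lithium (not isolated) | [Li+].[CH2-]S(=O)c1ccccc1 | intermediate
18 | (3R,4S)-4-hydroxy-3-methyl-1-(phenylsulfinyl)pentan-2-one (sulfur epimers) | O[C@@H](C)[C@@H](C)C(=O)CS(=O)c1ccccc1 | intermediate
19 | (4R,5S)-1-(dimethylamino)-5-hydroxy-4-methyl-2-(phenylsulfinyl)hex-1-en-3-one (not isolated) | O[C@@H](C)[C@@H](C)C(=O)C(=CN(C)C)S(=O)c1ccccc1 | intermediate
20 | (2S,3R)-2,3-dimethyl-5-(phenylsulfinyl)-2,3-dihydro-4H-pyran-4-one (sulfur epimers) | O1[C@@H](C)[C@@H](C)C(=O)C(S(=O)c2ccccc2)=C1 | intermediate
21 | trimethylsilyl (3S)-3-[(2S,3R)-5,7-dimethoxy-2,3-dimethyl-6-(3-methylbut-2-en-1-yl)-4-oxo-4a-(phenylsulfinyl)-5-[(trimethylsilyl)oxy]-3,4,4a,5,8,8a-hexahydro-2H-chromen-8-yl]-3-phenylpropanoate (cis-fused cycloadduct, mixture at C5, C8 and sulfur, not isolated) | COC1=C(CC=C(C)C)C(OC)(O[Si](C)(C)C)C2(S(=O)c3ccccc3)C(O[C@@H](C)[C@@H](C)C2=O)C1[C@H](CC(=O)O[Si](C)(C)C)c1ccccc1 | intermediate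
22 | trimethylsilyl (3S)-3-[(2S,3R)-5,7-dimethoxy-2,3-dimethyl-6-(3-methylbut-2-en-1-yl)-4-oxo-5-[(trimethylsilyl)oxy]-3,4,5,8-tetrahydro-2H-chromen-8-yl]-3-phenylpropanoate (not isolated) | COC1=C(CC=C(C)C)C(OC)(O[Si](C)(C)C)C2=C(O[C@@H](C)[C@@H](C)C2=O)C1[C@H](CC(=O)O[Si](C)(C)C)c1ccccc1 | intermediate
23 | trimethylsilyl (3R)-3-[(2S,3R)-7-methoxy-2,3-dimethyl-6-(3-methylbut-2-en-1-yl)-4-oxo-5-[(trimethylsilyl)oxy]chroman-8-yl]-3-phenylpropanoate | COc1c(CC=C(C)C)c(O[Si](C)(C)C)c2c(c1[C@H](CC(=O)O[Si](C)(C)C)c1ccccc1)O[C@@H](C)[C@@H](C)C2=O | intermediate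
24 | (3R)-3-[(2S,3R)-5-hydroxy-7-methoxy-2,3-dimethyl-6-(3-methylbut-2-en-1-yl)-4-oxochroman-8-yl]-3-phenylpropanoic acid | COc1c(CC=C(C)C)c(O)c2c(c1[C@H](CC(=O)O)c1ccccc1)O[C@@H](C)[C@@H](C)C2=O | target

## Step count and least certain steps

Total: 12 steps. Longest linear sequence: 8 steps (steps 1 to 6, then 11 and 12); the dienophile branch is 4 steps (steps 7 to 10).

**Step 11 (key step, proposed new method).**
- Most likely failure: insufficient reactivity between the hindered, tetrasubstituted diene and a dienophile whose β-oxygen still raises the LUMO. The diene would then be consumed by protodesilylation (by PhSOH or MeOH) or by a 1,5-hydrogen shift from Cα on heating.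
- Other possible failures: conjugate addition without ring closure (silyl transfer to the enolate oxygen), opening of ring B by β-elimination of O1 after the first bond has formed, and loss of silanol instead of methanol from C5, which would methylate O5.
- Fallback with known reactions only, setting out from 15 and 10 and returning at 24:
  - HC≡CMgBr adds to 15 to give the ynone (4R,5S)-5-hydroxy-4-methylhex-1-yn-3-one F1.
  - Ph3PAuCl/AgOTf (monovalent gold) closes F1 6-endo-dig to (2S,3R)-2,3-dimethyl-2,3-dihydro-4H-pyran-4-one F2.
  - A Me3SiOTf-catalysed vinylogous Mukaiyama–Michael addition of 10 to F2 gives, after aqueous work-up, (3S)-4-[(5R,6S)-5,6-dimethyl-4-oxotetrahydro-2H-pyran-2-yl]-5,7-dimethoxy-6-(3-methylbut-2-en-1-yl)-7-oxo-3-phenylhept-5-enoic acid F3.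
  - LiN(SiMe3)2 effects Dieckmann closure of the less hindered ketone enolate onto the methyl ester to give (3S)-3-[(2S,3R)-7-methoxy-2,3-dimethyl-6-(3-methylbut-2-en-1-yl)-4,5-dioxo-3,4,4a,5,8,8a-hexahydro-2H-chromen-8-yl]-3-phenylpropanoic acid F4.
  - NBS brominates the carbon between the two carbonyls to give (3S)-3-[(2S,3R)-4a-bromo-7-methoxy-2,3-dimethyl-6-(3-methylbut-2-en-1-yl)-4,5-dioxo-3,4,4a,5,8,8a-hexahydro-2H-chromen-8-yl]-3-phenylpropanoic acid F5. Et3N then eliminates HBr and tautomerisation gives 24.

**Step 6.**
- Most likely failure: incomplete γ-deprotonation of the tetrasubstituted enoate (especially the geometric isomer whose γ-methylene is remote from the ester), partial C-silylation, and hydrolytic loss of the ketene acetal and silyl ester during handling.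
- Fallback, setting out from 8 and 20 and returning at 24: the dianion 9 is generated as before but not silylated, and 20 is added at −78 °C. Conjugate addition of the γ-carbon to the α-sulfinyl enone, then Claisen-type closure of the sulfinyl-stabilised enolate onto the methyl ester on warming, should give (3S)-3-[(2S,3R)-7-methoxy-2,3-dimethyl-6-(3-methylbut-2-en-1-yl)-4,5-dioxo-4a-(phenylsulfinyl)-3,4,4a,5,8,8a-hexahydro-2H-chromen-8-yl]-3-phenylpropanoic acid F6. F6 loses benzenesulfenic acid and tautomerises to 24 on mild acidic work-up. This anionic annulation needs no silyl diene.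

**Step 4.**
- Most likely failure: competing C-methylation of the ambident enolate, giving a quaternary β-keto ester that cannot form the diene.
- Fallback, setting out from 6 and returning at 7: HC(OMe)3 with catalytic TsOH in MeOH converts the ketone into the dimethyl ketal 1-allyl 7-methyl (3R)-5,5-dimethoxy-6-(3-methylbut-2-en-1-yl)-3-phenylheptanedioate F7. Me3SiOTf/iPr2NEt at −40 °C then eliminates methanol toward the ester-activated C6–H to give 7. Any regioisomeric enol ether converges at 9 in step 6.

**Step 10.**
- Most likely failure: epimerisation at the methyl-bearing α-centre (future C3) during the amine-releasing condensation or the acid treatment, or incomplete ring closure.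
- Fallback, setting out from 15 and returning at 20: F1 and F2 are made as described for step 11, so ring closure becomes a neutral gold-catalysed step. PhSCl adds to the enol ether double bond of F2 and Et3N eliminates HCl to give (2S,3R)-2,3-dimethyl-5-(phenylthio)-2,3-dihydro-4H-pyran-4-one F8. One equivalent of mCPBA at −78 °C oxidises sulfur to give 20.

## Further compounds

F1 | step 11 | (4R,5S)-5-hydroxy-4-methylhex-1-yn-3-one | O[C@@H](C)[C@@H](C)C(=O)C#C
F2 | step 11 | (2S,3R)-2,3-dimethyl-2,3-dihydro-4H-pyran-4-one | O1[C@@H](C)[C@@H](C)C(=O)C=C1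
F3 | step 11 | (3S)-4-[(5R,6S)-5,6-dimethyl-4-oxotetrahydro-2H-pyran-2-yl]-5,7-dimethoxy-6-(3-methylbut-2-en-1-yl)-7-oxo-3-phenylhept-5-enoic acid (mixture at the two new centres) | COC(=O)C(CC=C(C)C)=C(OC)C([C@H](CC(=O)O)c1ccccc1)C1CC(=O)[C@H](C)[C@H](C)O1
F4 | step 11 | (3S)-3-[(2S,3R)-7-methoxy-2,3-dimethyl-6-(3-methylbut-2-en-1-yl)-4,5-dioxo-3,4,4a,5,8,8a-hexahydro-2H-chromen-8-yl]-3-phenylpropanoic acid | COC1=C(CC=C(C)C)C(=O)C2C(O[C@@H](C)[C@@H](C)C2=O)C1[C@H](CC(=O)O)c1ccccc1
F5 | step 11 | (3S)-3-[(2S,3R)-4a-bromo-7-methoxy-2,3-dimethyl-6-(3-methylbut-2-en-1-yl)-4,5-dioxo-3,4,4a,5,8,8a-hexahydro-2H-chromen-8-yl]-3-phenylpropanoic acid | COC1=C(CC=C(C)C)C(=O)C2(Br)C(O[C@@H](C)[C@@H](C)C2=O)C1[C@H](CC(=O)O)c1ccccc1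
F6 | step 6 | (3S)-3-[(2S,3R)-7-methoxy-2,3-dimethyl-6-(3-methylbut-2-en-1-yl)-4,5-dioxo-4a-(phenylsulfinyl)-3,4,4a,5,8,8a-hexahydro-2H-chromen-8-yl]-3-phenylpropanoic acid | COC1=C(CC=C(C)C)C(=O)C2(S(=O)c3ccccc3)C(O[C@@H](C)[C@@H](C)C2=O)C1[C@H](CC(=O)O)c1ccccc1
F7 | step 4 | 1-allyl 7-methyl (3R)-5,5-dimethoxy-6-(3-methylbut-2-en-1-yl)-3-phenylheptanedioate | COC(=O)C(CC=C(C)C)C(OC)(OC)C[C@H](CC(=O)OCC=C)c1ccccc1
F8 | step 10 | (2S,3R)-2,3-dimethyl-5-(phenylthio)-2,3-dihydro-4H-pyran-4-one | O1[C@@H](C)[C@@H](C)C(=O)C(Sc2ccccc2)=C1
A1 | alternative 1 | (2S,3S,4S)-7-methoxy-5-(methoxymethoxy)-2,3-dimethylchroman-4-ol (2,3-cis) | COc1cc2O[C@@H](C)[C@@H](C)[C@H](O)c2c(OCOC)c1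
A2 | alternative 2 | methyl (3R)-3-[4-ethoxy-2-hydroxy-6-methoxy-5-(3-methylbut-2-en-1-yl)phenyl]-3-phenylpropanoate | COc1c(CC=C(C)C)c(OCC)cc(O)c1[C@H](CC(=O)OC)c1ccccc1
A3 | alternative 3 | methyl (3R)-3-[(2S,3R)-7-methoxy-2,3-dimethyl-6-(3-methylbut-2-en-1-yl)-4-oxo-5-[(triisopropylsilyl)oxy]chroman-8-yl]-3-phenylpropanoate | COc1c(CC=C(C)C)c(O[Si](C(C)C)(C(C)C)C(C)C)c2c(c1[C@H](CC(=O)OC)c1ccccc1)O[C@@H](C)[C@@H](C)C2=O
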